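**Retrosynthetic overview**
1. C12–C13 is made last, by Negishi coupling of a C12 alkylzinc with methyl (Z)-4-acetoxy-3-iodobut-2-enoate; retention at the alkenyl carbon gives the 13E enoate.
2. The trans C5–H and the C6=C7 alkene come from a palladium-catalysed reductive 1,3-transposition of a C7 allylic formate, itself made from a C5=C6–C7=O enone; the C7 oxygen is a relay and is removed.
3. Ring B is built in one flask from the enolsilane of 2,2,6-trimethylcyclohexanone (ring A, bought) and an alkylidene acetoacetate: C9–C10 by enantioselective Mukaiyama–Michael addition, then ring closure C5–C6 by aldol condensation.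
4. Enabling feature: C5 is the carbonyl carbon of ring A between quaternary C4 and C10, so it cannot enolise and can only accept; C6–C7(=O)–C8(CO2Me) is an acetoacetate unit whose methyl carbon C6 is the one nucleophile that reaches C5 through a six-membered ring.
5. Ring order: A (starting material), then B (key step); ketone, methyl acetoacetate and a protected 3-hydroxypropanal supply every ring B atom.

Key step: step 3

Remark: labdane numbering is used for all intermediates (ring A = C1–C5 and C10, ring B = C5–C10, C17 = ester carbon on C8, side chain C11–C16). Keto ester 8 is drawn as its keto tautomer with the C8 ester equatorial, as expected at equilibrium. t-Bu-box = 2,2'-(propane-2,2-diyl)bis(4-tert-butyl-4,5-dihydro-1,3-oxazole), and the route is written for the ligand antipode that leads to (9R).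

**Step 1**
Reactants: 1 2,2,6-trimethylcyclohexan-1-one (racemic)
Product: 2 trimethyl[(2,6,6-trimethylcyclohex-1-en-1-yl)oxy]silane
Conditions: LiN(i-Pr)2, THF, −78 → 0 °C; Me3SiCl, −78 °C → rt
Reagents that add atoms: chlorotrimethylsilane, C[Si](C)(C)Cl
Why: Only one carbon next to the carbonyl (the future C10) carries hydrogen, so enolate formation and O-silylation (silyl enol ether synthesis) can give only this tetrasubstituted enol ether, and the stereocentre of 1 is erased.

**Step 2**
Reactants: 3 3-[(tert-butyldiphenylsilyl)oxy]propanal; 4 methyl acetoacetate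
Product: 5 methyl 2-acetyl-5-[(tert-butyldiphenylsilyl)oxy]pent-2-enoate (E/Z mixture)
Conditions: piperidine (10 mol %), AcOH (10 mol %), CH2Cl2, 4 Å MS, 0 °C → rt
Reagents that add atoms: none
Why: Knoevenagel condensation of an unbranched aldehyde with a 1,3-dicarbonyl compound under piperidinium acetate catalysis is standard, and both alkene isomers offer the same carbon (C9) to the next step.

**Step 3**
Reactants: 2 silyl enol ether; 5 alkylidene acetoacetate
Product: 8 methyl (8R,9R,10S)-12-[(tert-butyldiphenylsilyl)oxy]-7-oxo-13,14,15,16-tetranorlabd-5-en-17-oate (ring B: C5=C6–C7(=O)–C8(CO2Me)–C9–C10), via Michael adduct 6 (not isolated), via aldol 7 (not isolated)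
Conditions: [Cu(L)](SbF6)2 (10 mol %, L = the enantiomer of t-Bu-box that gives the 9R configuration), (CF3)2CHOH (2 equiv), PhMe–CH2Cl2, −78 → −20 °C; evaporate; LiN(i-Pr)2 (3 equiv), THF, −78 → −20 °C; AcOH; p-TsOH·H2O (10 mol %), PhH, 60 °C
Reagents that add atoms: none
Why: Proposed new method: a cationic copper–bis(oxazoline) complex binds the 1,3-dicarbonyl unit of 5 as a chelate and the enolsilane 2 adds through its fully substituted carbon C10 to C9 (Mukaiyama–Michael addition), hexafluoroisopropanol taking over the silyl group to release keto ester 6; the closest known reaction type is the copper–bis(oxazoline)-catalysed addition of enolsilanes to alkylidene malonates, which has not been shown with a tetrasubstituted ketone enolsilane, with an acetoacetate-derived acceptor or in one flask with a ring closure. LiN(i-Pr)2 then turns 6 into its 1,3-dicarbonyl dianion, whose terminal carbanion C6 adds to the C5 ketone of ring A in a 6-(enolendo)-exo-trig aldol closure of ring B (7), and acid removes water toward C6, the only neighbour of C5 that carries hydrogen, to give the C5=C6–C7=O enone. C9 is set by the ligand, which shields one face of the chelated alkylidene carbon, and C10 by a synclinal, hetero-Diels–Alder-like approach in which the silyloxy group lies over the chelated dicarbonyl unit and the ring methylene C1 points away from the C9 substituent, so that C11 and the C10 methyl become cis on ring B (H9 anti to the methyl); C8 is not set kinetically and should settle as the equatorial ester or its enol. The step needs bond formation at C10 to outrun proton transfer from the acidic gamma position (C11) of 5, which the non-basic Lewis-acid conditions secure, and gamma rather than alpha reactivity of the keto ester in the closure, which the dianion secures because alpha attack would give a four-membered ring.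

**Step 4**
Reactants: 8 enone keto ester
Product: 9 methyl (7R,8R,9R,10S)-12-[(tert-butyldiphenylsilyl)oxy]-7-hydroxy-13,14,15,16-tetranorlabd-5-en-17-oate
Conditions: NaBH4, CeCl3·7H2O, MeOH, −78 → −40 °C
Reagents that add atoms: none
Why: Luche reduction: the cerium-activated enone should be attacked 1,2 on the face opposite to the angular C10 methyl (as with steroidal 4-en-3-ones), which puts the C7 hydroxyl on the methyl face, while C8 is carried through in its equatorial keto form.

**Step 5**
Reactants: 9 allylic alcohol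
Product: 10 methyl (7R,8R,9R,10S)-12-[(tert-butyldiphenylsilyl)oxy]-7-(formyloxy)-13,14,15,16-tetranorlabd-5-en-17-oate
Conditions: HCO2H, Ac2O (premixed), pyridine, CH2Cl2, 0 °C
Reagents that add atoms: acetic formic anhydride (made in the flask from formic acid and acetic anhydride), CC(=O)OC=O
Why: Formylation with the mixed anhydride (esterification) works on hindered secondary alcohols and installs the internal hydride source without touching C7 or C8.

**Step 6**
Reactants: 10 allylic formate
Product: 11 methyl (5R,8S,9R,10S)-12-[(tert-butyldiphenylsilyl)oxy]-13,14,15,16-tetranorlabd-6-en-17-oate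
Conditions: Pd(OAc)2 (5 mol %), n-Bu3P (5 mol %), THF, 25 °C
Reagents that add atoms: none
Why: Palladium-catalysed hydrogenolysis of an allylic formate (Tsuji–Trost type ionisation, then decarboxylation to a palladium hydride): palladium enters anti to the formate, that is on the face opposite to the C10 methyl, and should pass hydride from its own face to the more substituted allyl terminus C5, giving the trans ring fusion and the C6=C7 alkene.

**Step 7**
Reactants: 11 silyl ether
Product: 12 methyl (5R,8S,9R,10S)-12-hydroxy-13,14,15,16-tetranorlabd-6-en-17-oate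
Conditions: HF·pyridine, pyridine, THF, 0 °C → rt
Reagents that add atoms: none
Why: Fluoride-mediated silyl ether cleavage under buffered, non-basic conditions should neither epimerise C8 nor move the alkene into conjugation; the alcohol is used at once because it could lactonise onto C17.

**Step 8**
Reactants: 12 primary alcohol
Product: 13 methyl (5R,8S,9R,10S)-12-iodo-13,14,15,16-tetranorlabd-6-en-17-oate
Conditions: I2, PPh3, imidazole, CH2Cl2, 0 °C
Reagents that add atoms: iodine, II
Why: Appel-type iodination of a primary alcohol runs under neutral conditions and leaves the allylic ester and the alkene alone.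

**Step 9**
Reactants: 14 methyl 4-hydroxybut-2-ynoate
Product: 15 methyl 4-acetoxybut-2-ynoate
Conditions: Ac2O, pyridine, DMAP (cat.), CH2Cl2, 0 °C
Reagents that add atoms: acetic anhydride, CC(=O)OC(C)=O
Why: Acetylation of a primary propargylic alcohol (esterification) is routine.

**Step 10**
Reactants: 15 alkynoate
Product: 16 methyl (2Z)-4-acetoxy-3-iodobut-2-enoate
Conditions: NaI, AcOH, 70 °C
Reagents that add atoms: sodium iodide, [Na+].[I-]
Why: Hydroiodination of a 2-alkynoate is a conjugate addition of iodide followed by protonation anti to it, which should give the (Z)-3-iodo enoate (iodine cis to the ester, CH2OAc trans).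

**Step 11**
Reactants: 13 alkyl iodide; 16 alkenyl iodide
Product: 18 dimethyl (5R,8S,9R,10S,13E)-16-acetoxylabda-6,13-diene-15,17-dioate (target), via alkylzinc iodide 17 (not isolated)
Conditions: Zn dust (Me3SiCl/BrCH2CH2Br-activated), THF–DMA, 40 °C; then 16, PdCl2(dppf) (5 mol %), rt
Reagents that add atoms: none
Why: Negishi coupling: zinc inserts into the primary C–I bond in the presence of the ester, and palladium-catalysed coupling with the alkenyl iodide proceeds with retention, so C12 ends cis to the C15 ester (13E).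

**Compound list**
1 | 2,2,6-trimethylcyclohexan-1-one (racemic) | CC1CCCC(C)(C)C1=O | starting material
2 | trimethyl[(2,6,6-trimethylcyclohex-1-en-1-yl)oxy]silane | CC1=C(O[Si](C)(C)C)C(C)(C)CCC1 | intermediate
3 | 3-[(tert-butyldiphenylsilyl)oxy]propanal | O=CCCO[Si](c1ccccc1)(c1ccccc1)C(C)(C)C | starting material
4 | methyl acetoacetate | COC(=O)CC(C)=O | starting material
5 | methyl 2-acetyl-5-[(tert-butyldiphenylsilyl)oxy]pent-2-enoate (E/Z mixture) | COC(=O)C(=CCCO[Si](c1ccccc1)(c1ccccc1)C(C)(C)C)C(C)=O | intermediate
6 | methyl (3R)-2-acetyl-5-[(tert-butyldiphenylsilyl)oxy]-3-[(1S)-1,3,3-trimethyl-2-oxocyclohexyl]pentanoate (C2 epimers and enol) | CC(C)(C)[Si](c1ccccc1)(c1ccccc1)OCC[C@H](C(C(=O)OC)C(C)=O)[C@]1(C)CCCC(C)(C)C1=O | intermediate (not isolated)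
7 | methyl (8R,9R,10S)-12-[(tert-butyldiphenylsilyl)oxy]-5-hydroxy-7-oxo-13,14,15,16-tetranorlabdan-17-oate (C5 epimers) | CC(C)(C)[Si](c1ccccc1)(c1ccccc1)OCC[C@@H]1[C@@H](C(=O)OC)C(=O)CC2(O)C(C)(C)CCC[C@@]12C | intermediate (not isolated)
8 | methyl (8R,9R,10S)-12-[(tert-butyldiphenylsilyl)oxy]-7-oxo-13,14,15,16-tetranorlabd-5-en-17-oate | CC(C)(C)[Si](c1ccccc1)(c1ccccc1)OCC[C@@H]1[C@@H](C(=O)OC)C(=O)C=C2C(C)(C)CCC[C@@]12C | intermediate
9 | methyl (7R,8R,9R,10S)-12-[(tert-butyldiphenylsilyl)oxy]-7-hydroxy-13,14,15,16-tetranorlabd-5-en-17-oate | CC(C)(C)[Si](c1ccccc1)(c1ccccc1)OCC[C@@H]1[C@@H](C(=O)OC)[C@H](O)C=C2C(C)(C)CCC[C@@]12C | intermediate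
10 | methyl (7R,8R,9R,10S)-12-[(tert-butyldiphenylsilyl)oxy]-7-(formyloxy)-13,14,15,16-tetranorlabd-5-en-17-oate | CC(C)(C)[Si](c1ccccc1)(c1ccccc1)OCC[C@@H]1[C@@H](C(=O)OC)[C@H](OC=O)C=C2C(C)(C)CCC[C@@]12C | intermediate
11 | methyl (5R,8S,9R,10S)-12-[(tert-butyldiphenylsilyl)oxy]-13,14,15,16-tetranorlabd-6-en-17-oate | CC(C)(C)[Si](c1ccccc1)(c1ccccc1)OCC[C@@H]1[C@@H](C(=O)OC)C=C[C@@H]2C(C)(C)CCC[C@@]12C | intermediate
12 | methyl (5R,8S,9R,10S)-12-hydroxy-13,14,15,16-tetranorlabd-6-en-17-oate | OCC[C@@H]1[C@@H](C(=O)OC)C=C[C@@H]2C(C)(C)CCC[C@@]12C | intermediate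
13 | methyl (5R,8S,9R,10S)-12-iodo-13,14,15,16-tetranorlabd-6-en-17-oate | ICC[C@@H]1[C@@H](C(=O)OC)C=C[C@@H]2C(C)(C)CCC[C@@]12C | intermediate
14 | methyl 4-hydroxybut-2-ynoate | COC(=O)C#CCO | starting material
15 | methyl 4-acetoxybut-2-ynoate | COC(=O)C#CCOC(C)=O | intermediate
16 | methyl (2Z)-4-acetoxy-3-iodobut-2-enoate | COC(=O)/C=C(\I)COC(C)=O | intermediate
17 | [(5R,8S,9R,10S)-17-methoxy-17-oxo-13,14,15,16-tetranorlabd-6-en-12-yl]zinc iodide | I[Zn]CC[C@@H]1[C@@H](C(=O)OC)C=C[C@@H]2C(C)(C)CCC[C@@]12C | intermediate (not isolated)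
18 | dimethyl (5R,8S,9R,10S,13E)-16-acetoxylabda-6,13-diene-15,17-dioate | COC(=O)/C=C(\CC[C@@H]1[C@@H](C(=O)OC)C=C[C@@H]2C(C)(C)CCC[C@@]12C)COC(C)=O | target

**Step count and risks**
Total step count: 11. Longest linear sequence: 8 steps (3 and 4 → 5 → 8 → 9 → 10 → 11 → 12 → 13 → 18).

Steps most likely to fail:

Step 3 (bears the label "Proposed new method:"). What may go wrong is lack of turnover or poor facial and simple diastereoselection when the fully substituted enolsilane carbon has to bond to C9 on the chiral copper complex, and incomplete closure if copper salts are carried into the dianion stage. The fallback uses known chemistry and sets out from 2 and 5. TiCl4-promoted Mukaiyama–Michael addition (CH2Cl2, −78 °C) gives the racemic keto ester F1, which is isolated and purified. LiN(i-Pr)2 (2.2 equiv) and then p-TsOH close ring B through the racemic aldol F2 to the racemic enone keto ester F3. Luche reduction gives the racemic allylic alcohol F4, whose antipodes are separated by preparative chromatography on a chiral stationary phase. The (7R,8R,9R,10S) antipode is 9, where the route is rejoined.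

Step 6. What may go wrong is hydride delivery to the less hindered allyl terminus C7, or loss of the C8 proton from the allylpalladium intermediate to give a diene ester, because C5 lies between two quaternary carbons. The fallback sets out from 9. A Mitsunobu reaction with 2-nitrobenzenesulfonyl hydrazide (PPh3, DEAD, N-methylmorpholine, THF, −30 °C) gives, with inversion at C7, the sulfonyl hydrazine F5. On warming it loses the sulfinic acid to give the allylic diazene F6, which transfers hydrogen to C5 on its own face with loss of N2 (retro-ene) and gives 11, where the route is rejoined. Inversion followed by suprafacial transfer leads to the same C5 configuration as the palladium path.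

Step 11. What may go wrong is beta-acetoxy elimination or ionisation of the allylic acetate once palladium has inserted into 16, or slow zinc insertion into 13. The fallback sets out from 14. NaI in AcOH gives methyl (2Z)-4-hydroxy-3-iodobut-2-enoate F7, and Me2(t-Bu)SiCl with imidazole gives its silyl ether F8. Negishi coupling of F8 with the zinc reagent 17 gives the 16-silyl ether F9. HF·pyridine frees the 16-alcohol F10, which cannot lactonise because its hydroxymethyl group is trans to the C15 ester. Ac2O in pyridine then gives 18, where the route is rejoined.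

**Further compounds**
F1 | step 3 | racemic methyl 2-acetyl-5-[(tert-butyldiphenylsilyl)oxy]-3-(1,3,3-trimethyl-2-oxocyclohexyl)pentanoate (6 and its antipode) | CC(C)(C)[Si](c1ccccc1)(c1ccccc1)OCC[C@H](C(C(=O)OC)C(C)=O)[C@]1(C)CCCC(C)(C)C1=O.CC(C)(C)[Si](c1ccccc1)(c1ccccc1)OCC[C@@H](C(C(=O)OC)C(C)=O)[C@@]1(C)CCCC(C)(C)C1=O
F2 | step 3 | racemic aldol (7 and its antipode) | CC(C)(C)[Si](c1ccccc1)(c1ccccc1)OCC[C@@H]1[C@@H](C(=O)OC)C(=O)CC2(O)C(C)(C)CCC[C@@]12C.CC(C)(C)[Si](c1ccccc1)(c1ccccc1)OCC[C@H]1[C@H](C(=O)OC)C(=O)CC2(O)C(C)(C)CCC[C@]12C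
F3 | step 3 | racemic enone keto ester (8 and its antipode) | CC(C)(C)[Si](c1ccccc1)(c1ccccc1)OCC[C@@H]1[C@@H](C(=O)OC)C(=O)C=C2C(C)(C)CCC[C@@]12C.CC(C)(C)[Si](c1ccccc1)(c1ccccc1)OCC[C@H]1[C@H](C(=O)OC)C(=O)C=C2C(C)(C)CCC[C@]12C
F4 | step 3 | racemic allylic alcohol (9 and its antipode) | CC(C)(C)[Si](c1ccccc1)(c1ccccc1)OCC[C@@H]1[C@@H](C(=O)OC)[C@H](O)C=C2C(C)(C)CCC[C@@]12C.CC(C)(C)[Si](c1ccccc1)(c1ccccc1)OCC[C@H]1[C@H](C(=O)OC)[C@@H](O)C=C2C(C)(C)CCC[C@]12C
F5 | step 6 | methyl (7S,8R,9R,10S)-7-[1-(2-nitrophenylsulfonyl)hydrazinyl]-12-[(tert-butyldiphenylsilyl)oxy]-13,14,15,16-tetranorlabd-5-en-17-oate | CC(C)(C)[Si](c1ccccc1)(c1ccccc1)OCC[C@@H]1[C@@H](C(=O)OC)[C@@H](N(N)S(=O)(=O)c3ccccc3[N+](=O)[O-])C=C2C(C)(C)CCC[C@@]12C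
F6 | step 6 | methyl (7S,8R,9R,10S)-7-diazenyl-12-[(tert-butyldiphenylsilyl)oxy]-13,14,15,16-tetranorlabd-5-en-17-oate | CC(C)(C)[Si](c1ccccc1)(c1ccccc1)OCC[C@@H]1[C@@H](C(=O)OC)[C@@H](N=N)C=C2C(C)(C)CCC[C@@]12C
F7 | step 11 | methyl (2Z)-4-hydroxy-3-iodobut-2-enoate | COC(=O)/C=C(\I)CO
F8 | step 11 | methyl (2Z)-4-[(tert-butyldimethylsilyl)oxy]-3-iodobut-2-enoate | COC(=O)/C=C(\I)CO[Si](C)(C)C(C)(C)C
F9 | step 11 | dimethyl (5R,8S,9R,10S,13E)-16-[(tert-butyldimethylsilyl)oxy]labda-6,13-diene-15,17-dioate | COC(=O)/C=C(\CC[C@@H]1[C@@H](C(=O)OC)C=C[C@@H]2C(C)(C)CCC[C@@]12C)CO[Si](C)(C)C(C)(C)C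
F10 | step 11 | dimethyl (5R,8S,9R,10S,13E)-16-hydroxylabda-6,13-diene-15,17-dioate | COC(=O)/C=C(\CC[C@@H]1[C@@H](C(=O)OC)C=C[C@@H]2C(C)(C)CCC[C@@]12C)CO
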